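## Retrosynthetic overview

1. **Feature.** Ring A (C1–C2–C3–C4–C5–C10) holds the cis methyl pair on C4 and quaternary C5, and an oxygen on C2 that stands 1,4 to C5. This is the retron of a [4+2] union of (E)-2-methylbut-2-enal (C4, C5, C6, both methyls) with a 2-silyloxydiene (C3, C2, C1, C10) whose C10 terminus carries C9–C8 as a ketal-masked acetyl group.
2. **Ring A first.** The cycloaddition makes C3–C4 and C5–C10 and sets C4, C5 and C10. C2 is then set by bulky-hydride reduction of the unmasked ketone.
3. **Ring B second (C5–C6–C7–C8–C9–C10).** The C6 formyl group is homologated to the C7 aldehyde, the acetyl group is unmasked, and aldol condensation C8→C7 gives the trans-fused 7-en-9-one.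
4. **Ring B oxygenation and side chain.** C9 is reduced and inverted, the alkene is epoxidised on the α face under hydroxyl direction, and the epoxide is opened trans-diaxially at C7 with an isopropenyl copper reagent (sets C7 and C8).
5. **Endgame.** C9 is acylated selectively with (Z)-3-methylpent-2-enoic acid (from syn-carbocupration of ethyl pent-2-ynoate), and C2 is desilylated.

Key step: step 4

**Conventions.** All compounds keep the target numbering: C14 is the methyl on C5, C15 the methyl on C4, and C11–C13 the isopropenyl group. β is the face of the C5 methyl. The target is 4β,5β-dimethyl, 10α-H (trans-decalin), 2α-OH (axial), 7β-isopropenyl (axial), 8α-OH (axial) and 9α-O-acyl (equatorial), that is 2S,4S,5R,7R,8R,9S,10R.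

**Assumption.** In the accepted binding model of this catalyst class (boron on the formyl oxygen, formyl C–H···O contact, s-trans enal stacked on the neighbouring phenyl group), the (S)-catalyst is taken to leave the C2 Re side of an α-methyl enal open. The target needs bond formation on the C2 Si / C3 Re side of 7, so the (R)-catalyst is specified. The sense is checked on 8, and the antipodal catalyst is made the same way should it prove opposite.

## Route

**Step 1**
Reactants: 1 ethyl pyruvate
Product: 2 ethyl 2-methyl-1,3-dioxolane-2-carboxylate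
Conditions: HOCH2CH2OH, p-TsOH·H2O (cat.), toluene, reflux, Dean–Stark
Reagents that add atoms: ethylene glycol, OCCO
Why: Acid-catalysed ketalisation with azeotropic water removal works well on the activated α-keto ester carbonyl and leaves the ester untouched.

**Step 2**
Reactants: 2 ethyl 2-methyl-1,3-dioxolane-2-carboxylate; 3 1-(triphenylphosphoranylidene)propan-2-one
Product: 5 (E)-4-(2-methyl-1,3-dioxolan-2-yl)but-3-en-2-one, via ketal aldehyde 4 (not isolated)
Conditions: i-Bu2AlH, CH2Cl2, −78 °C; MeOH; then 3, −78 °C → rt
Reagents that add atoms: none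
Why: Partial reduction of the α,α-dialkoxy ester stops at the aluminium hemiacetal, and the non-enolisable aldehyde released on warming is caught in a Wittig olefination whose stabilised ylide should give the E-enone.

**Step 3**
Reactants: 5 (E)-4-(2-methyl-1,3-dioxolan-2-yl)but-3-en-2-one
Product: 6 (E)-2-(tert-butyldimethylsilyloxy)-4-(2-methyl-1,3-dioxolan-2-yl)buta-1,3-diene
Conditions: TBSOTf, Et3N, Et2O, 0 °C
Reagents that add atoms: tert-butyldimethylsilyl triflate, CC(C)(C)[Si](C)(C)OS(=O)(=O)C(F)(F)F
Why: In this silyl enol ether formation by soft enolisation only the methyl protons can be removed, because the γ-carbon (C9) is fully substituted, so a single cross-conjugated diene with the E-alkene retained is expected.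

**Step 4 (key step)**
Reactants: 6 (E)-2-(tert-butyldimethylsilyloxy)-4-(2-methyl-1,3-dioxolan-2-yl)buta-1,3-diene; 7 (E)-2-methylbut-2-enal
Product: 8 (1R,2R,6S)-4-(tert-butyldimethylsilyloxy)-1,6-dimethyl-2-(2-methyl-1,3-dioxolan-2-yl)cyclohex-3-ene-1-carbaldehyde (ring A aldehyde; C4 and C5 methyls cis; C9 cis to the C5 methyl)
Conditions: (R)-3,3-diphenyl-1-(o-tolyl)tetrahydro-1H,3H-pyrrolo[1,2-c][1,3,2]oxazaborole (20 mol %), HNTf2 (18 mol %), CH2Cl2, −78 → −40 °C; Et3N quench
Reagents that add atoms: none
Why: The cationic boron Lewis acid binds the formyl oxygen of s-trans 7, lowers its LUMO and shields one π-face, and a concerted, asynchronous, suprafacial [4+2] cycloaddition follows in which C3–C4 runs ahead of C5–C10; the closest known reaction type is the oxazaborolidinium-catalysed Diels–Alder reaction of α-substituted enals with 2-silyloxydienes. Ring A is closed in this one intermolecular cycloaddition, both new σ-bonds being ring bonds of the six-membered carbocycle. C4 and C5 are fixed by the catalyst-selected enal face (C2 Si / C3 Re of 7) together with the E geometry of 7, which is carried over as the cis C4/C5 methyl pair. C10 is fixed by the E geometry of 6 and the exo-formyl arrangement, which is expected because the endo alternative presses the catalyst-bound formyl group against the C2 silyloxy group while the α-methyl group pays no such penalty; this places C9 cis to the C5 methyl. The step needs regioselectivity, and the substrate secures it twice: the 2-silyloxy group makes C3 the most nucleophilic terminus (oxygen at C2 ends 1,4 to C5), and the C10 substituent directs ortho to the formyl-bearing carbon, both towards the same isomer. A minor endo adduct would be removed here by chromatography, and C10 later sits α to the C9 ketone, where the required equatorial arrangement is also the thermodynamic one.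

**Step 5**
Reactants: 8 ring A aldehyde
Product: 9 methyl enol ether (C5–CH=CH–OMe, E/Z mixture; silyl enol ether and ketal retained)
Conditions: Ph3P(CH2OMe)Cl, KN(SiMe3)2, THF, 0 °C → rt
Reagents that add atoms: (methoxymethyl)triphenylphosphonium chloride, COC[P+](c1ccccc1)(c1ccccc1)c1ccccc1.[Cl-]
Why: Wittig methoxymethylenation uses a small, reactive ylide that adds even to hindered non-enolisable aldehydes, the base-stable silyl enol ether and ketal survive, and the alkene geometry is irrelevant because both isomers converge in step 9.

**Step 6**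
Reactants: 9 methyl enol ether
Product: 10 C2 ketone (cyclohexanone; methyl enol ether and ketal retained)
Conditions: n-Bu4NF, AcOH, THF, 0 °C
Reagents that add atoms: none
Why: Fluoride-induced cleavage of the silyl enol ether with buffered protonation of the enolate frees the ketone, while the methyl enol ether and the ketal are inert to fluoride and no stereocentre is α to the new carbonyl.

**Step 7**
Reactants: 10 C2 ketone
Product: 11 2α-alcohol (axial OH)
Conditions: LiBH(s-Bu)3 (L-Selectride), THF, −78 °C; H2O
Reagents that add atoms: none
Why: In this diastereoselective ketone reduction ring A sits in the chair with the C10 ketal group, the C6 chain and the C4 methyl equatorial, so the bulky trialkylborohydride attacks equatorially and should set C2 as the axial 2α-alcohol.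

**Step 8**
Reactants: 11 2α-alcohol
Product: 12 2α-TBS ether
Conditions: TBSCl, imidazole, DMF, 40 °C
Reagents that add atoms: tert-butyldimethylsilyl chloride, CC(C)(C)[Si](C)(C)Cl
Why: Standard silyl ether protection under mildly basic conditions spares the acid-labile enol ether and ketal and masks C2–OH through the C9 inversion and the final acylation.

**Step 9**
Reactants: 12 2α-TBS ether
Product: 13 keto aldehyde (C5–CH2–CHO, C10–C(O)CH3, 2α-OTBS)
Conditions: p-TsOH·H2O (cat.), THF/H2O 4:1, rt
Reagents that add atoms: water, O
Why: Mild acid hydrolysis cleaves the enol ether to the C7 aldehyde and the dioxolane to the C9 methyl ketone in one operation, and a secondary TBS ether should withstand these conditions.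

**Step 10**
Reactants: 13 keto aldehyde
Product: 15 trans-fused 7-en-9-one (2α-OTBS; 4β,5β-dimethyl; 10α-H), via aldol 14 (not isolated)
Conditions: KOH (0.3 equiv), MeOH, 0 °C → rt
Reagents that add atoms: none
Why: In this intramolecular aldol condensation only the pairing of the C8 methyl enolate with the C7 aldehyde gives an unstrained six-membered ring (the other pairings would give four-membered rings), E1cB loss of water gives the enone, and C10 keeps its equatorial acyl arrangement and hence the trans ring fusion.

**Step 11**
Reactants: 15 trans-fused 7-en-9-one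
Product: 16 9β-allylic alcohol (pseudoaxial OH)
Conditions: i-Bu2AlH, CH2Cl2, −78 °C; Rochelle salt work-up
Reagents that add atoms: none
Why: In this 1,2-reduction of the enone the β-face trajectory at C9 is blocked by the syn-axial C5 methyl, so hydride should enter from the α face; any minor 9α-epimer is 18 itself and is combined after step 13.

**Step 12**
Reactants: 16 9β-allylic alcohol
Product: 17 9α-(4-nitrobenzoate)
Conditions: 4-O2NC6H4CO2H, PPh3, DIAD, toluene, 0 °C → rt
Reagents that add atoms: 4-nitrobenzoic acid, OC(=O)c1ccc(cc1)[N+](=O)[O-]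
Why: In the Mitsunobu inversion the activated pseudoaxial allylic oxygen is displaced by SN2 attack from the open α face, which sets C9 in the required α (equatorial) configuration.

**Step 13**
Reactants: 17 9α-(4-nitrobenzoate)
Product: 18 9α-allylic alcohol
Conditions: K2CO3 (cat.), MeOH, rt
Reagents that add atoms: none
Why: Base-catalysed transesterification removes the activated aryl ester by acyl–oxygen cleavage, so C9 and the TBS ether are untouched.

**Step 14**
Reactants: 18 9α-allylic alcohol
Product: 19 7α,8α-epoxy-9α-ol
Conditions: mCPBA, CH2Cl2, 0 °C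
Reagents that add atoms: 3-chloroperoxybenzoic acid, OOC(=O)c1cccc(Cl)c1
Why: In this hydroxyl-directed (Henbest) peracid epoxidation the pseudoequatorial 9α-OH and the β-face shielding by the C5 methyl both steer oxygen to the α face.

**Step 15**
Reactants: 19 7α,8α-epoxy-9α-ol; 20 isopropenylmagnesium bromide
Product: 21 7β-isopropenyl-8α,9α-diol (2α-OTBS)
Conditions: 20 (5 equiv), CuI (20 mol %), THF, −30 → 0 °C; aq NH4Cl
Reagents that add atoms: none
Why: In this copper-catalysed Grignard opening of an epoxide the Fürst–Plattner (trans-diaxial) rule sends carbon to C7 from the β face and leaves the 8α-oxygen axial (the regiochemistry that 2α,3α-epoxy-5α-steroids show despite their syn-axial angular methyl), the C9 alkoxide further disfavours attack at C8, and inversion at C7 with retention at C8 sets both centres.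

**Step 16**
Reactants: 22 ethyl pent-2-ynoate
Product: 23 ethyl (Z)-3-methylpent-2-enoate
Conditions: Me2CuLi (from MeLi, CuI), THF, −78 °C; MeOH, −78 °C
Reagents that add atoms: methyllithium, [Li]C
Why: Syn-carbocupration of the ynoate puts methyl and copper cis, and protonation at low temperature with retention leaves ethyl cis to the ester, which is the Z-enoate.

**Step 17**
Reactants: 23 ethyl (Z)-3-methylpent-2-enoate
Product: 24 (Z)-3-methylpent-2-enoic acid
Conditions: LiOH, THF/MeOH/H2O, rt; then 1 M HCl
Reagents that add atoms: lithium hydroxide, [Li+].[OH-]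
Why: Mild saponification does not touch the trisubstituted alkene geometry.

**Step 18**
Reactants: 21 7β-isopropenyl-8α,9α-diol; 24 (Z)-3-methylpent-2-enoic acid
Product: 25 9α-[(Z)-3-methylpent-2-enoate] with free 8α-OH and 2α-OTBS
Conditions: 24 (1.1 equiv), DCC, DMAP (10 mol %), CH2Cl2, −20 → 0 °C
Reagents that add atoms: none
Why: In this Steglich esterification the equatorial 9α-OH should be acylated faster than the axial 8α-OH, which has two syn-axial hydrogens and the isopropenyl-bearing C7 next to it, and carbodiimide activation avoids the acid chloride/vinylketene pathway that could scramble the Z-alkene.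

**Step 19**
Reactants: 25 9α-ester
Product: 26 target CNP0129603.1
Conditions: HF·pyridine, pyridine/THF, 0 °C → rt
Reagents that add atoms: none
Why: Fluoride-mediated desilylation in a weakly acidic medium frees the 2α-OH without the base-induced C9→C8 acyl migration and leaves the isopropenyl group and the enoate intact.

## Compound list

1 | ethyl pyruvate | CCOC(=O)C(C)=O | starting material
2 | ethyl 2-methyl-1,3-dioxolane-2-carboxylate | CCOC(=O)C1(C)OCCO1 | intermediate
3 | 1-(triphenylphosphoranylidene)propan-2-one | CC(=O)C=P(c1ccccc1)(c1ccccc1)c1ccccc1 | starting material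
4 | 2-methyl-1,3-dioxolane-2-carbaldehyde (ketal aldehyde, not isolated) | O=CC1(C)OCCO1 | intermediate
5 | (E)-4-(2-methyl-1,3-dioxolan-2-yl)but-3-en-2-one | CC(=O)/C=C/C1(C)OCCO1 | intermediate
6 | (E)-2-(tert-butyldimethylsilyloxy)-4-(2-methyl-1,3-dioxolan-2-yl)buta-1,3-diene | C=C(O[Si](C)(C)C(C)(C)C)/C=C/C1(C)OCCO1 | intermediate
7 | (E)-2-methylbut-2-enal | C/C=C(\C)C=O | starting material
8 | (1R,2R,6S)-4-(TBSO)-1,6-dimethyl-2-(2-methyl-1,3-dioxolan-2-yl)cyclohex-3-ene-1-carbaldehyde | O=C[C@]1(C)[C@@H](C)CC(O[Si](C)(C)C(C)(C)C)=C[C@H]1C2(C)OCCO2 | intermediate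
9 | methyl enol ether of the homologated aldehyde (E/Z mixture) | COC=C[C@]1(C)[C@@H](C)CC(O[Si](C)(C)C(C)(C)C)=C[C@H]1C2(C)OCCO2 | intermediate
10 | C2 ketone | COC=C[C@]1(C)[C@@H](C)CC(=O)C[C@H]1C2(C)OCCO2 | intermediate
11 | 2α-alcohol | COC=C[C@]1(C)[C@@H](C)C[C@H](O)C[C@H]1C2(C)OCCO2 | intermediate
12 | 2α-TBS ether | COC=C[C@]1(C)[C@@H](C)C[C@H](O[Si](C)(C)C(C)(C)C)C[C@H]1C2(C)OCCO2 | intermediate
13 | keto aldehyde | O=CC[C@]1(C)[C@@H](C)C[C@H](O[Si](C)(C)C(C)(C)C)C[C@H]1C(C)=O | intermediate
14 | 7-hydroxy-9-ketone (aldol, C7 epimers, not isolated) | OC1C[C@]2(C)[C@@H](C)C[C@H](O[Si](C)(C)C(C)(C)C)C[C@H]2C(=O)C1 | intermediate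
15 | trans-fused 7-en-9-one | O=C1C=CC[C@]2(C)[C@@H](C)C[C@H](O[Si](C)(C)C(C)(C)C)C[C@@H]12 | intermediate
16 | 9β-allylic alcohol | O[C@H]1C=CC[C@]2(C)[C@@H](C)C[C@H](O[Si](C)(C)C(C)(C)C)C[C@@H]12 | intermediate
17 | 9α-(4-nitrobenzoate) | O=C(O[C@@H]1C=CC[C@]2(C)[C@@H](C)C[C@H](O[Si](C)(C)C(C)(C)C)C[C@@H]12)c3ccc(cc3)[N+](=O)[O-] | intermediate
18 | 9α-allylic alcohol | O[C@@H]1C=CC[C@]2(C)[C@@H](C)C[C@H](O[Si](C)(C)C(C)(C)C)C[C@@H]12 | intermediate
19 | 7α,8α-epoxy-9α-ol | O3[C@@H]1C[C@]2(C)[C@@H](C)C[C@H](O[Si](C)(C)C(C)(C)C)C[C@H]2[C@H](O)[C@@H]13 | intermediate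
20 | isopropenylmagnesium bromide | C=C(C)[Mg]Br | starting material
21 | 7β-isopropenyl-8α,9α-diol, 2α-OTBS | C=C(C)[C@H]1C[C@]2(C)[C@@H](C)C[C@H](O[Si](C)(C)C(C)(C)C)C[C@H]2[C@H](O)[C@@H]1O | intermediate
22 | ethyl pent-2-ynoate | CCC#CC(=O)OCC | starting material
23 | ethyl (Z)-3-methylpent-2-enoate | CCOC(=O)/C=C(/C)CC | intermediate
24 | (Z)-3-methylpent-2-enoic acid | OC(=O)/C=C(/C)CC | intermediate
25 | 9α-[(Z)-3-methylpent-2-enoate], 8α-OH, 2α-OTBS | C=C(C)[C@H]1C[C@]2(C)[C@@H](C)C[C@H](O[Si](C)(C)C(C)(C)C)C[C@H]2[C@H](OC(=O)/C=C(/C)CC)[C@@H]1O | intermediate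
26 | CNP0129603.1 | C=C(C)[C@H]1C[C@]2(C)[C@@H](C)C[C@H](O)C[C@H]2[C@H](OC(=O)/C=C(/C)CC)[C@@H]1O | target

## Step count

Total: 19 steps. Longest linear sequence: 17 steps (steps 1–15, 18 and 19, from ethyl pyruvate).

## Steps most likely to fail

**Step 4.**
- **What may go wrong.** The cationic Lewis acid may ionise the allylic ketal or protodesilylate the diene. Closure of the crowded C5–C10 bond may be slow. An achiral silyl triflimide background cycle may erode facial selectivity.
- **Fallback.** It sets out from 6 and 7 and gives up catalyst control in favour of a Lewis-acid-free cycloaddition followed by resolution.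
- **Cycloaddition.** Heating in toluene with BHT in a sealed tube (or high pressure at rt) should give 8 together with its mirror image ent-8 F1.
- **Carrying the racemate forward.** Steps 5–7 applied to the racemate deliver, besides 9, 10 and 11, their antipodes ent-9 F2, ent-10 F3 and ent-11 F4.
- **Resolution.** Esterification of the racemic alcohol with (S)-2-methoxy-2-phenylacetic acid (DCC, DMAP) gives two diastereomers, the (S)-O-methylmandelate of 11 F5 and the (S)-O-methylmandelate of ent-11 F6, which are separated by chromatography or crystallisation. LiOH in aqueous THF cleaves F5, and the route is rejoined at 11.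

**Step 15.**
- **What may go wrong.** Axial attack at C7 next to the syn-axial C5 methyl may be slow enough for magnesium-halide-promoted halohydrin formation or epoxide rearrangement to take over.
- **Fallback.** It sets out from 19 and brings in the carbon as a small linear nucleophile that is branched afterwards.
- **Sequence.** LiC≡CH·H2NCH2CH2NH2 in DMSO/THF opens the epoxide trans-diaxially to the 7β-ethynyl-8α,9α-diol F7. Zirconium-catalysed methylalumination (AlMe3, Cp2ZrCl2, CH2Cl2) then places methyl on the internal alkyne carbon, and protonolysis of the vinylalane gives the isopropenyl group. The route is rejoined at 21.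

**Step 12.**
- **What may go wrong.** E2 loss of the activated pseudoaxial C9 oxygen with the antiperiplanar axial C10–H (diene formation), or SN2′ capture at C7, may outrun direct displacement.
- **Fallback.** It sets out from 15 and replaces kinetic reduction plus inversion by thermodynamic control.
- **Sequence.** Meerwein–Ponndorf–Verley reduction under equilibrating conditions (Al(Oi-Pr)3, i-PrOH/toluene, reflux) is 1,2-selective and reversible. It should therefore drain into the equatorial 9α-alcohol, which avoids the syn-axial contact with the C5 methyl. The route is rejoined at 18 without any new compound.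

## Further compounds

F1 | step 4 | ent-8 | O=C[C@@]1(C)[C@H](C)CC(O[Si](C)(C)C(C)(C)C)=C[C@@H]1C2(C)OCCO2
F2 | step 4 | ent-9 | COC=C[C@@]1(C)[C@H](C)CC(O[Si](C)(C)C(C)(C)C)=C[C@@H]1C2(C)OCCO2
F3 | step 4 | ent-10 | COC=C[C@@]1(C)[C@H](C)CC(=O)C[C@@H]1C2(C)OCCO2
F4 | step 4 | ent-11 | COC=C[C@@]1(C)[C@H](C)C[C@@H](O)C[C@@H]1C2(C)OCCO2
F5 | step 4 | (S)-O-methylmandelate of 11 | COC=C[C@]1(C)[C@@H](C)C[C@H](OC(=O)[C@@H](OC)c3ccccc3)C[C@H]1C2(C)OCCO2
F6 | step 4 | (S)-O-methylmandelate of ent-11 | COC=C[C@@]1(C)[C@H](C)C[C@@H](OC(=O)[C@@H](OC)c3ccccc3)C[C@@H]1C2(C)OCCO2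
F7 | step 15 | 7β-ethynyl-8α,9α-diol, 2α-OTBS | C#C[C@H]1C[C@]2(C)[C@@H](C)C[C@H](O[Si](C)(C)C(C)(C)C)C[C@H]2[C@H](O)[C@@H]1O
F0 | step 12 | none | none
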